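**Plan**

- Retrosynthesis: with the acetal and silyl groups removed and ring B taken back to its 1,4-dihydro level, the cuts are C1'–C6' and C2'–C3' (ring B becomes a C2-ethynyl chromanone plus 2-(trimethylsilyloxy)butadiene), then C2–C(sp) (acetylide onto a chromone), O1–C2 with C2 as a one-carbon unit (enaminone), and C8–C1'' (geranyl bromide onto phloroacetophenone).
- Enabling feature: ring B is held to C2 through C1' alone; its C1'–C2' edge is a masked ethynyl group and C3'–C6' with the C4' oxygen is a masked 2-oxybutadiene. While C2 carries the alkyne and not the 4-hydroxyphenyl ring, the C2–O1 bond has no quinone methide path to opening.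
- Forward order: ring A is bought and C-geranylated; ring C closes by enaminone cyclisation to the 8-geranylchromone; C2 is alkynylated; ring B is built last by cobalt-catalysed [4+2] addition, dehydrogenated, and all protecting groups are removed in one acidic step.
- Stereochemistry: the only stereocentre, C2 (S), comes from ligand-controlled addition of a copper acetylide to the Re face of a 4-silyloxybenzopyrylium ion and is carried through neutral or mildly acidic steps; the 2''E olefin is bought with geranyl bromide.

Key step: step 6

Assumption: (S)-StackPhos is taken to be the ligand antipode that sends the acetylide to the Re face of C2; if a model chromone shows the opposite sense, (R)-StackPhos is used and nothing else changes.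

In the names below, geranyl means (2E)-3,7-dimethylocta-2,6-dien-1-yl and MOM means methoxymethyl.

**Step 1**
Reactants: 1 2,4,6-trihydroxyacetophenone; 2 geranyl bromide
Product: 3 1-(3-geranyl-2,4,6-trihydroxyphenyl)ethanone
Conditions: K2CO3, acetone, reflux (1 in 1.5-fold excess, dried before use)
Reagents that add atoms: none
Why: The phloroglucinol-type phenoxide of 1 is a soft carbon nucleophile, so SN2 attack on the primary allylic bromide at one of the two equivalent free ring positions (C-alkylation of a phenolate) gives the C3-geranyl compound with the E olefin untouched, the excess of 1 limiting O-alkylation and double alkylation.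

**Step 2**
Reactants: 3 1-(3-geranyl-2,4,6-trihydroxyphenyl)ethanone
Product: 4 1-[3-geranyl-2-hydroxy-4,6-bis(methoxymethoxy)phenyl]ethanone
Conditions: MOMCl (2.1 equiv), iPr2NEt (2.5 equiv), CH2Cl2, 0 °C → rt
Reagents that add atoms: chloromethyl methyl ether, COCCl
Why: Williamson-type O-alkylation takes the 4-OH and the 6-OH, whereas the 2-OH, wedged between the geranyl and acetyl groups and held in the hydrogen-bonded chelate with the carbonyl group, is expected to stay free, and this is the hydroxyl whose ring closure places the geranyl group at C8.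

**Step 3**
Reactants: 4 1-[3-geranyl-2-hydroxy-4,6-bis(methoxymethoxy)phenyl]ethanone
Product: 6 8-geranyl-5,7-bis(methoxymethoxy)-4H-chromen-4-one, via enaminone 5 (not isolated)
Conditions: Me2NCH(OMe)2 (3 equiv), toluene, 90 °C; evaporate; AcOH/toluene (1:4), 60 °C
Reagents that add atoms: N,N-dimethylformamide dimethyl acetal, COC(OC)N(C)C
Why: Condensation of the methyl ketone with the formamide acetal gives the vinylogous amide 5, and under weak acid the free 2-OH adds to its β-carbon (6-endo oxa-Michael addition) and dimethylamine is lost, a standard enaminone route to chromones that is mild enough for the aryl acetals and the geranyl chain.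

**Step 4**
Reactants: 6 8-geranyl-5,7-bis(methoxymethoxy)-4H-chromen-4-one; 7 trimethylsilylacetylene
Product: 9 (2S)-8-geranyl-5,7-bis(methoxymethoxy)-2-[(trimethylsilyl)ethynyl]chroman-4-one, via silyl enol ether 8 (not isolated)
Conditions: CuI (10 mol%), (S)-StackPhos (11 mol%), TBSOTf (1.3 equiv), iPr2NEt (1.6 equiv), toluene, −78 → −40 °C; then 1 M HCl, THF, 0 °C
Reagents that add atoms: tert-butyldimethylsilyl triflate, CC(C)(C)[Si](C)(C)OS(=O)(=O)C(F)(F)F (its silyl group is carried by intermediate 8 only)
Why: TBSOTf silylates the C4 carbonyl to a 4-silyloxybenzopyrylium ion and the copper acetylide formed from 7, CuI and the amine adds to C2 (copper-catalysed enantioselective alkynylation of chromones), the StackPhos-bound monovalent copper exposing the Re face so that the 2S centre results, while the bulky silyl triflate at low temperature with amine present should spare the MOM acetals and the cold dilute acid hydrolyses only the silyl enol ether 8.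

**Step 5**
Reactants: 9 (2S)-8-geranyl-5,7-bis(methoxymethoxy)-2-[(trimethylsilyl)ethynyl]chroman-4-one
Product: 10 (2S)-2-ethynyl-8-geranyl-5,7-bis(methoxymethoxy)chroman-4-one
Conditions: AgNO3 (10 mol%), acetone/H2O (10:1), rt, dark
Reagents that add atoms: none
Why: Silver-catalysed protodesilylation of the alkynylsilane runs at neutral pH, so the C(sp)–Si bond is cleaved without the base that could open ring C by a retro-oxa-Michael reaction and racemise C2.

**Step 6**
Reactants: 10 (2S)-2-ethynyl-8-geranyl-5,7-bis(methoxymethoxy)chroman-4-one; 11 2-(trimethylsilyloxy)buta-1,3-diene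
Product: 12 (2S)-8-geranyl-5,7-bis(methoxymethoxy)-2-[4-(trimethylsilyloxy)cyclohexa-1,4-dien-1-yl]chroman-4-one
Conditions: CoBr2(dppe) (10 mol%), Zn powder (20 mol%), ZnI2 (20 mol%), 11 (3 equiv), CH2Cl2, rt; filtration through neutral alumina, used at once
Reagents that add atoms: none
Why: Zinc reduces CoBr2(dppe) to monovalent cobalt and ZnI2 takes up bromide, so a cationic dppe–cobalt fragment binds the s-cis diene 11 and the ethynyl group of 10, couples them oxidatively to a cobaltacycle of trivalent cobalt and releases the 1,4-cyclohexadiene by reductive elimination, a formal [4+2] addition. The closest known reaction type is the cobalt-catalysed neutral Diels–Alder reaction of unactivated terminal alkynes with 2-silyloxybutadienes. Ring B closes by intermolecular [4+2] annulation on the metal, with C1'–C6' and C2'–C3' as the two new bonds and no tether involved. No stereocentre is created, and C2 is a spectator because the medium is neutral and aprotic and the propargylic C2–O1 bond is not ionised. The step needs para regiochemistry (siloxy carbon C4' opposite C1'), which the dppe-ligated catalyst imposes on 2-substituted dienes and terminal alkynes. It also needs chemoselectivity for the alkyne, secured because the trisubstituted geranyl olefins and the ketone do not enter this cobalt cycle, while the excess of 11 in CH2Cl2 should hold back alkyne cyclotrimerisation.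

**Step 7**
Reactants: 12 (2S)-8-geranyl-5,7-bis(methoxymethoxy)-2-[4-(trimethylsilyloxy)cyclohexa-1,4-dien-1-yl]chroman-4-one
Product: 13 (2S)-8-geranyl-5,7-bis(methoxymethoxy)-2-[4-(trimethylsilyloxy)phenyl]chroman-4-one
Conditions: DDQ (1.05 equiv), toluene, 0 °C → rt
Reagents that add atoms: none
Why: DDQ abstracts hydride from the doubly allylic C6' methylene to give a cation stabilised by the C4' siloxy group and loss of the C3' proton gives the benzene ring (dehydrogenation of a 1,4-cyclohexadiene), which should be much faster than attack on the geranyl chain or ring C with one equivalent in the cold, and partial loss of the labile aryl silyl group here would be of no consequence.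

**Step 8**
Reactants: 13 (2S)-8-geranyl-5,7-bis(methoxymethoxy)-2-[4-(trimethylsilyloxy)phenyl]chroman-4-one
Product: 14 sophoraflavanone A [(2S)-8-geranyl-5,7-dihydroxy-2-(4-hydroxyphenyl)chroman-4-one]
Conditions: 3 M aq. HCl/MeOH (1:10), 40 °C, argon
Reagents that add atoms: none
Why: Acid-catalysed transacetalisation in methanol removes both MOM groups and solvolysis removes the aryl trimethylsilyl ether, the medium staying mildly acidic so that no phenoxide forms (the species that would open the C2–O1 bond through a quinone methide and racemise C2) and the geranyl olefins are not protonated to a significant extent.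

**Compound list**

1 | 2,4,6-trihydroxyacetophenone | CC(=O)c1c(O)cc(O)cc1O | starting material
2 | geranyl bromide, (2E)-1-bromo-3,7-dimethylocta-2,6-diene | CC(C)=CCC/C(C)=C/CBr | starting material
3 | 1-(3-geranyl-2,4,6-trihydroxyphenyl)ethanone | CC(C)=CCC/C(C)=C/Cc1c(O)cc(O)c(C(C)=O)c1O | intermediate
4 | 1-[3-geranyl-2-hydroxy-4,6-bis(methoxymethoxy)phenyl]ethanone | CC(C)=CCC/C(C)=C/Cc1c(OCOC)cc(OCOC)c(C(C)=O)c1O | intermediate
5 | (2E)-3-(dimethylamino)-1-[3-geranyl-2-hydroxy-4,6-bis(methoxymethoxy)phenyl]prop-2-en-1-one | CC(C)=CCC/C(C)=C/Cc1c(OCOC)cc(OCOC)c(C(=O)/C=C/N(C)C)c1O | intermediate (not isolated)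
6 | 8-geranyl-5,7-bis(methoxymethoxy)-4H-chromen-4-one | CC(C)=CCC/C(C)=C/Cc1c(OCOC)cc(OCOC)c2c1OC=CC2=O | intermediate
7 | trimethylsilylacetylene | C#C[Si](C)(C)C | starting material
8 | (2S)-4-(tert-butyldimethylsilyloxy)-8-geranyl-5,7-bis(methoxymethoxy)-2-[(trimethylsilyl)ethynyl]-2H-chromene | CC(C)=CCC/C(C)=C/Cc1c(OCOC)cc(OCOC)c2c1O[C@H](C#C[Si](C)(C)C)C=C2O[Si](C)(C)C(C)(C)C | intermediate (not isolated)
9 | (2S)-8-geranyl-5,7-bis(methoxymethoxy)-2-[(trimethylsilyl)ethynyl]chroman-4-one | CC(C)=CCC/C(C)=C/Cc1c(OCOC)cc(OCOC)c2c1O[C@H](C#C[Si](C)(C)C)CC2=O | intermediate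
10 | (2S)-2-ethynyl-8-geranyl-5,7-bis(methoxymethoxy)chroman-4-one | CC(C)=CCC/C(C)=C/Cc1c(OCOC)cc(OCOC)c2c1O[C@H](C#C)CC2=O | intermediate
11 | 2-(trimethylsilyloxy)buta-1,3-diene | C=CC(=C)O[Si](C)(C)C | starting material
12 | (2S)-8-geranyl-5,7-bis(methoxymethoxy)-2-[4-(trimethylsilyloxy)cyclohexa-1,4-dien-1-yl]chroman-4-one | CC(C)=CCC/C(C)=C/Cc1c(OCOC)cc(OCOC)c2c1O[C@H](C1=CCC(O[Si](C)(C)C)=CC1)CC2=O | intermediate
13 | (2S)-8-geranyl-5,7-bis(methoxymethoxy)-2-[4-(trimethylsilyloxy)phenyl]chroman-4-one | CC(C)=CCC/C(C)=C/Cc1c(OCOC)cc(OCOC)c2c1O[C@H](c1ccc(O[Si](C)(C)C)cc1)CC2=O | intermediate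
14 | sophoraflavanone A, (2S)-8-geranyl-5,7-dihydroxy-2-(4-hydroxyphenyl)chroman-4-one | CC(C)=CCC/C(C)=C/Cc1c(O)cc(O)c2c1O[C@H](c1ccc(O)cc1)CC2=O | target

**Totals**

Total step count: 8. Longest linear sequence: 8 steps (from 1).

**Steps most likely to fail**

Step 4. The risk is poor facial discrimination in the acetylide addition, because the C8 geranyl group beside O1 and the 5-OMOM group peri to the silylated carbonyl crowd the benzopyrylium ion in a way simpler chromones do not. The fallback gives up catalyst control and sets out from 6. The same addition with CuI and PPh3 in place of the chiral ligand (TBSOTf, iPr2NEt, 7, toluene) would give racemic 4-(tert-butyldimethylsilyloxy)-8-geranyl-5,7-bis(methoxymethoxy)-2-[(trimethylsilyl)ethynyl]-2H-chromene F1, hydrolysed on cold acidic work-up to racemic 8-geranyl-5,7-bis(methoxymethoxy)-2-[(trimethylsilyl)ethynyl]chroman-4-one F2. Preparative chromatography of F2 on a chiral stationary phase (amylose tris(3,5-dimethylphenylcarbamate) on silica) would then separate the enantiomers; (2R)-8-geranyl-5,7-bis(methoxymethoxy)-2-[(trimethylsilyl)ethynyl]chroman-4-one F3 is set aside and the 2S enantiomer is compound 9, where the route is rejoined.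

Step 6. The risk is diversion of the cobalt catalyst: alkyne cyclotrimerisation, binding of the metal or of ZnI2 by the C4 carbonyl and 5-OMOM pair, erosion of the para orientation, or hydrolysis of the silyl enol ether before it is used. The fallback brings ring B in intact and sets out from 6. Asymmetric conjugate addition of 4-(methoxymethoxy)phenylboronic acid under divalent palladium catalysis (Pd(OCOCF3)2, the t-BuPyOx antipode that leads to the 2S product, NH4PF6, H2O, ClCH2CH2Cl, 60 °C) would give (2S)-8-geranyl-5,7-bis(methoxymethoxy)-2-[4-(methoxymethoxy)phenyl]chroman-4-one F4. The conditions of step 8 would then remove the three acetals and rejoin the route at 14; the C2–O1 bond stays protected against quinone methide opening until that last step, since the 4'-oxygen is masked.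

Step 7. The risk is over-oxidation (hydride abstraction by DDQ at the doubly activated C1'' methylene of the geranyl chain or dehydrogenation of ring C) and hydrolysis of the silyl enol ether by the acidic hydroquinone before ring B is aromatised. The fallback is a Saegusa–Ito dehydrogenation, which acts only at the silyl enol ether, and sets out from 12. Pd(OAc)2 (1.1 equiv) in MeCN at rt would form the palladium enolate at C5', and β-hydride loss from C6' would give (2S)-8-geranyl-5,7-bis(methoxymethoxy)-2-(4-oxocyclohexa-1,5-dien-1-yl)chroman-4-one F5. F5 tautomerises in the flask to (2S)-8-geranyl-2-(4-hydroxyphenyl)-5,7-bis(methoxymethoxy)chroman-4-one F6. The conditions of step 8 applied to F6 rejoin the route at 14.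

**Further compounds**

F1 | step 4 | racemic 4-(tert-butyldimethylsilyloxy)-8-geranyl-5,7-bis(methoxymethoxy)-2-[(trimethylsilyl)ethynyl]-2H-chromene | CC(C)=CCC/C(C)=C/Cc1c(OCOC)cc(OCOC)c2c1OC(C#C[Si](C)(C)C)C=C2O[Si](C)(C)C(C)(C)C
F2 | step 4 | racemic 8-geranyl-5,7-bis(methoxymethoxy)-2-[(trimethylsilyl)ethynyl]chroman-4-one | CC(C)=CCC/C(C)=C/Cc1c(OCOC)cc(OCOC)c2c1OC(C#C[Si](C)(C)C)CC2=O
F3 | step 4 | (2R)-8-geranyl-5,7-bis(methoxymethoxy)-2-[(trimethylsilyl)ethynyl]chroman-4-one | CC(C)=CCC/C(C)=C/Cc1c(OCOC)cc(OCOC)c2c1O[C@@H](C#C[Si](C)(C)C)CC2=O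
F4 | step 6 | (2S)-8-geranyl-5,7-bis(methoxymethoxy)-2-[4-(methoxymethoxy)phenyl]chroman-4-one | CC(C)=CCC/C(C)=C/Cc1c(OCOC)cc(OCOC)c2c1O[C@H](c1ccc(OCOC)cc1)CC2=O
F5 | step 7 | (2S)-8-geranyl-5,7-bis(methoxymethoxy)-2-(4-oxocyclohexa-1,5-dien-1-yl)chroman-4-one | CC(C)=CCC/C(C)=C/Cc1c(OCOC)cc(OCOC)c2c1O[C@H](C1=CCC(=O)C=C1)CC2=O
F6 | step 7 | (2S)-8-geranyl-2-(4-hydroxyphenyl)-5,7-bis(methoxymethoxy)chroman-4-one | CC(C)=CCC/C(C)=C/Cc1c(OCOC)cc(OCOC)c2c1O[C@H](c1ccc(O)cc1)CC2=O
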